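**Retrosynthetic overview**
1. Target 35 ⇐ C1=C10 epoxidation of trienolide 34 ⇐ unmasking of the α-methylene lactone and the 2-OH in 31.
2. Ten-membered ring ⇐ ring expansion: Grob-type 1,4-fragmentation of the C5–C10 ring-fusion bond of trans-decalin mesylate aldehyde 28, which creates both E ring double bonds.
3. 28 ⇐ decalin 16 by Rubottom oxidation, borane reduction/hydroboration, Mannich masking, angeloylation and mesylation; ring B of 16 ⇐ ring-closing metathesis (C7=C8).
4. γ-Lactone ⇐ NHK addition to the C6 aldehyde and oxidative lactonisation; ketone 10 ⇐ enone 5 by trans-selective dithiane conjugate addition/allylation; 5 ⇐ organocatalytic Michael/aldol of 2 with 3.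
5. Ring order: ring A (cyclohexenone) → γ-lactone → ring B → ten-membered carbocycle → epoxide.

Convention: atoms carry germacrane/eudesmane numbers C1–C15 in every intermediate; α/β refer to the usual drawing with the C10 methyl (C14) β. Assumption: the Michael step shows the usual facial bias of the (S)-diarylprolinol silyl ether.

**Route**

Step 1
Reactants: 1 acrolein
Product: 2 3-[(4-methoxybenzyl)oxy]propanal
Conditions: 4-MeOC6H4CH2OH, ClCH2CO2H (cat.), NaOH (cat.), AcOH, 40 °C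
Reagents that add atoms: 4-methoxybenzyl alcohol, COc1ccc(CO)cc1
Why: Oxa-Michael addition of the benzylic alcohol to acrolein gives the β-alkoxy aldehyde that carries the future C15–C4–C5 unit, and no stereocentre is formed.

Step 2
Reactants: 2 3-[(4-methoxybenzyl)oxy]propanal, 3 ethyl vinyl ketone
Product: 5 (R)-4-{[(4-methoxybenzyl)oxy]methyl}-2-methylcyclohex-2-en-1-one, via keto aldehyde 4 (not isolated)
Conditions: (S)-α,α-diphenylprolinol trimethylsilyl ether (10 mol %), catechol (20 mol %), 3 (1.5 equiv), neat, 4 °C; then LiOH (20 mol %), i-PrOH, 25 °C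
Reagents that add atoms: none
Why: Enamine (Jørgensen–Hayashi) Michael addition to the vinyl ketone followed by intramolecular aldol condensation, in which the shielded enamine face sets the C4 stereocentre (R), which is no longer enolisable in enone 5.

Step 3
Reactants: 5 (R)-4-{[(4-methoxybenzyl)oxy]methyl}-2-methylcyclohex-2-en-1-one, 6 1,3-dithiane, 7 allyl bromide
Product: 10 (2R,3S,4R)-2-allyl-3-(1,3-dithian-2-yl)-4-{[(4-methoxybenzyl)oxy]methyl}-2-methylcyclohexan-1-one, via 2-lithio-1,3-dithiane 8 (not isolated), via lithium enolate 9 (not isolated)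
Conditions: 6, n-BuLi, THF, −30 °C; HMPA, then 5, −78 °C; then 7, −78 → 0 °C
Reagents that add atoms: none
Why: HMPA-promoted 1,4-addition of the dithiane anion occurs trans to the C4 side chain and the regiodefined enolate 9 is allylated trans to the new C5 substituent, creating the quaternary C10 (tandem conjugate addition–enolate alkylation).

Step 4
Reactants: 10 (2R,3S,4R)-2-allyl-3-(1,3-dithian-2-yl)-4-{[(4-methoxybenzyl)oxy]methyl}-2-methylcyclohexan-1-one
Product: 11 (1S,2R,6R)-2-allyl-6-{[(4-methoxybenzyl)oxy]methyl}-2-methyl-3-oxocyclohexane-1-carbaldehyde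
Conditions: MeI, CaCO3, MeCN/H2O (4:1), 45 °C
Reagents that add atoms: water, O
Why: S-Methylation turns the dithiane into a leaving group and hydrolysis (Corey–Seebach unmasking) releases the C6 aldehyde without touching ketone, alkene or PMB ether, with C5 staying in the equatorial trans arrangement.

Step 5
Reactants: 11 (1S,2R,6R)-2-allyl-6-{[(4-methoxybenzyl)oxy]methyl}-2-methyl-3-oxocyclohexane-1-carbaldehyde, 12 3-bromobut-3-en-1-ol
Product: 13 (2R,3S,4R)-2-allyl-3-[(1R)-1,4-dihydroxy-2-methylidenebutyl]-4-{[(4-methoxybenzyl)oxy]methyl}-2-methylcyclohexan-1-one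
Conditions: CrCl2 (4 equiv), NiCl2 (2 mol %), DMF, 25 °C
Reagents that add atoms: none
Why: Nozaki–Hiyama–Kishi addition of the alkenylchromium reagent is aldehyde-selective and follows Felkin–Anh control (attack anti to the quaternary C10), which sets the C6 carbinol (R, later 6α-O).

Step 6
Reactants: 13 (2R,3S,4R)-2-allyl-3-[(1R)-1,4-dihydroxy-2-methylidenebutyl]-4-{[(4-methoxybenzyl)oxy]methyl}-2-methylcyclohexan-1-one
Product: 15 (2R,3S,4R)-2-allyl-4-{[(4-methoxybenzyl)oxy]methyl}-2-methyl-3-[(2R)-3-methylidene-5-oxooxolan-2-yl]cyclohexan-1-one, via lactol 14 (not isolated)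
Conditions: TEMPO (20 mol %), PhI(OAc)2 (2.5 equiv), CH2Cl2, 25 °C
Reagents that add atoms: none
Why: TEMPO/PhI(OAc)2 oxidises only the primary alcohol, the hydroxy aldehyde closes to lactol 14 and this is oxidised on to the γ-lactone (oxidative lactonisation) with no change at any stereocentre.

Step 7
Reactants: 15 (2R,3S,4R)-2-allyl-4-{[(4-methoxybenzyl)oxy]methyl}-2-methyl-3-[(2R)-3-methylidene-5-oxooxolan-2-yl]cyclohexan-1-one
Product: 16 15-[(4-methoxybenzyl)oxy]-1-oxo-13-nor-eudesm-7-en-12,6α-olide (trans-decalin; 10β-CH3; 5α-H; 4α-CH2OPMB; 6β-H)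
Conditions: second-generation Grubbs catalyst (5 mol %), CH2Cl2 (5 mM), 40 °C
Reagents that add atoms: none
Why: Ring-closing metathesis of the trans-diequatorial allyl and 1,1-disubstituted alkene arms closes ring B as the trisubstituted C7=C8 cyclohexene with loss of ethene, giving the trans-decalin.

Step 8
Reactants: 16 15-[(4-methoxybenzyl)oxy]-1-oxo-13-nor-eudesm-7-en-12,6α-olide
Product: 18 2α-(tert-butyldimethylsilyloxy)-15-[(4-methoxybenzyl)oxy]-1-oxo-13-nor-eudesm-7-en-12,6α-olide, via silyl enol ether 17 (not isolated)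
Conditions: t-BuMe2SiOTf, Et3N, CH2Cl2, −78 → 0 °C; then mCPBA, NaHCO3, −40 °C
Reagents that add atoms: tert-butyldimethylsilyl triflate, CC(C)(C)[Si](C)(C)OS(=O)(=O)C(F)(F)F; mCPBA, OOC(=O)c1cccc(Cl)c1
Why: Ketone-selective soft enolisation and Rubottom oxidation, in which the peracid attacks the C1=C2 enol ether from the α face because the β face is blocked by the axial C10 methyl, giving the equatorial 2α-silyloxy ketone after 1,4-silyl shift.

Step 9
Reactants: 18 2α-(tert-butyldimethylsilyloxy)-15-[(4-methoxybenzyl)oxy]-1-oxo-13-nor-eudesm-7-en-12,6α-olide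
Product: 20 2α-(tert-butyldimethylsilyloxy)-1β,8α-dihydroxy-15-[(4-methoxybenzyl)oxy]-13-nor-eudesman-12,6α-olide (7α-H; trans-fused lactone), via organoborane 19 (not isolated)
Conditions: BH3·SMe2 (4 equiv), THF, 0 → 25 °C; then H2O2, aq. NaHCO3, 0 °C
Reagents that add atoms: hydrogen peroxide, OO
Why: Borane reduces the C1 ketone by axial (α) hydride delivery to the equatorial 1β-alcohol and hydroborates C7=C8 syn from the α face (anti to the axial C10 methyl, boron on the less substituted C8), so oxidation sets 7α-H and 8α-OH (hydroboration–oxidation).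

Step 10
Reactants: 20 2α-(tert-butyldimethylsilyloxy)-1β,8α-dihydroxy-15-[(4-methoxybenzyl)oxy]-13-nor-eudesman-12,6α-olide
Product: 22 13-(dimethylamino)-2α-(tert-butyldimethylsilyloxy)-1β,8α-dihydroxy-15-[(4-methoxybenzyl)oxy]eudesman-12,6α-olide (C11 epimers), via lactone enolate 21 (not isolated)
Conditions: LiN(i-Pr)2 (3.5 equiv), THF, −78 °C; then Me2N=CH2+ I−, −78 → 0 °C; H2O
Reagents that add atoms: dimethylmethylideneammonium iodide (Eschenmoser's salt), C[N+](C)=C.[I-]
Why: Mannich alkylation of the lactone enolate introduces C13 as a β-amino lactone, a masked α-methylene lactone that is inert to amines and bases in the following steps, and the C11 configuration is irrelevant because C11 becomes sp2 later.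

Step 11
Reactants: 22 13-(dimethylamino)-2α-(tert-butyldimethylsilyloxy)-1β,8α-dihydroxy-15-[(4-methoxybenzyl)oxy]eudesman-12,6α-olide, 23 angelic acid
Product: 25 8α-angeloyloxy-13-(dimethylamino)-2α-(tert-butyldimethylsilyloxy)-1β-hydroxy-15-[(4-methoxybenzyl)oxy]eudesman-12,6α-olide, via mixed anhydride 24 (not isolated)
Conditions: 23, 2,4,6-Cl3C6H2COCl, Et3N, toluene, 25 °C; then 22, DMAP, 60 °C
Reagents that add atoms: none
Why: Yamaguchi esterification acylates the accessible equatorial C8 hydroxyl while the neopentyl C1 hydroxyl (flanked by C10 and the silyloxy-bearing C2) stays free, and the mixed-anhydride method keeps the Z (angelate) geometry.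

Step 12
Reactants: 25 8α-angeloyloxy-13-(dimethylamino)-2α-(tert-butyldimethylsilyloxy)-1β-hydroxy-15-[(4-methoxybenzyl)oxy]eudesman-12,6α-olide
Product: 26 8α-angeloyloxy-13-(dimethylamino)-2α-(tert-butyldimethylsilyloxy)-1β-(methanesulfonyloxy)-15-[(4-methoxybenzyl)oxy]eudesman-12,6α-olide
Conditions: MsCl, Et3N, DMAP (cat.), CH2Cl2, 0 → 25 °C
Reagents that add atoms: methanesulfonyl chloride, CS(=O)(=O)Cl
Why: Sulfonylation of the remaining equatorial 1β-hydroxyl installs the nucleofuge antiperiplanar to the C5–C10 bond with retention at C1.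

Step 13
Reactants: 26 8α-angeloyloxy-13-(dimethylamino)-2α-(tert-butyldimethylsilyloxy)-1β-(methanesulfonyloxy)-15-[(4-methoxybenzyl)oxy]eudesman-12,6α-olide
Product: 27 8α-angeloyloxy-13-(dimethylamino)-2α-(tert-butyldimethylsilyloxy)-15-hydroxy-1β-(methanesulfonyloxy)eudesman-12,6α-olide
Conditions: CF3CO2H (1.1 equiv), then DDQ, CH2Cl2/H2O (18:1), 0 °C; aq. NaHCO3 work-up
Reagents that add atoms: none
Why: Oxidative PMB cleavage by DDQ (benzylic hydride abstraction, hydrolysis of the oxocarbenium ion) frees the C15 alcohol, and prior protonation protects the tertiary amine from DDQ.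

Step 14
Reactants: 27 8α-angeloyloxy-13-(dimethylamino)-2α-(tert-butyldimethylsilyloxy)-15-hydroxy-1β-(methanesulfonyloxy)eudesman-12,6α-olide
Product: 28 8α-angeloyloxy-13-(dimethylamino)-2α-(tert-butyldimethylsilyloxy)-1β-(methanesulfonyloxy)-15-oxoeudesman-12,6α-olide
Conditions: Dess–Martin periodinane, NaHCO3, CH2Cl2, 0 → 25 °C
Reagents that add atoms: none
Why: Dess–Martin oxidation gives the C15 aldehyde under buffered conditions, and any epimerisation at C4 is harmless because C4 becomes sp2 in the next step.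

Step 15
Reactants: 28 8α-angeloyloxy-13-(dimethylamino)-2α-(tert-butyldimethylsilyloxy)-1β-(methanesulfonyloxy)-15-oxoeudesman-12,6α-olide
Product: 31 (1(10)E,4Z)-8α-angeloyloxy-13-(dimethylamino)-2α-(tert-butyldimethylsilyloxy)-15-hydroxygermacra-1(10),4-dien-12,6α-olide, via enamine 29 (not isolated), via dienal 30 (not isolated)
Conditions: pyrrolidine (30 mol %), NaHCO3 (1.5 equiv), MeCN/CF3CH2OH/H2O (8:2:1), 45 °C; then CeCl3·7H2O, NaBH4, MeOH, −30 °C
Reagents that add atoms: none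
Why: Proposed new method: amine-catalysed (enamine-assisted) 1,4-fragmentation, in which pyrrolidine condenses with the C15 aldehyde to enamine 29, whose nitrogen lone pair pushes through C15=C4 into the aligned C5–C10 bond as the equatorial C1 mesylate ionises, so the ring-fusion bond of the trans-decalin breaks and the ten-membered ring forms with both double bonds E (C6 and C9 are equatorial, anti to C3–C4 and C1–C2), after which hydrolysis of the dienyl iminium ion returns the amine and NaBH4/CeCl3 reduces the labile dienal 30 in 1,2-fashion; the closest known reaction types are the strong-base enolate-assisted 1,4-fragmentation of eudesmane mesylates (Grob/Wharton/Marshall family) and amine-driven Grob fragmentations of γ-amino sulfonates.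

Step 16
Reactants: 31 (1(10)E,4Z)-8α-angeloyloxy-13-(dimethylamino)-2α-(tert-butyldimethylsilyloxy)-15-hydroxygermacra-1(10),4-dien-12,6α-olide
Product: 34 8α-angeloyloxy-2α,15-dihydroxygermacra-1(10)E,4Z,11(13)-trien-12,6α-olide, via methiodide 32 (not isolated), via silyl ether 33 (not isolated)
Conditions: MeI, MeCN, 25 °C; evaporate; then Bu4NF, THF, 0 → 25 °C
Reagents that add atoms: none
Why: Exhaustive N-methylation and fluoride-induced E1cB (Hofmann-type) elimination of trimethylamine unveil the α-methylene lactone, and the same fluoride cleaves the C2 silyl ether.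

Step 17
Reactants: 34 8α-angeloyloxy-2α,15-dihydroxygermacra-1(10)E,4Z,11(13)-trien-12,6α-olide
Product: 35 8α-angeloyloxy-1β,10α-epoxy-2α,15-dihydroxygermacra-4Z,11(13)-dien-12,6α-olide (EANPDB:COMP_00180)
Conditions: mCPBA (1.05 equiv), NaHCO3, CH2Cl2, −20 → 0 °C
Reagents that add atoms: mCPBA, OOC(=O)c1cccc(Cl)c1
Why: Prilezhaev epoxidation attacks the most electron-rich C1=C10 double bond (C4=C5 is deactivated by the allylic lactone oxygen, the two enoates are electron-poor) from its exposed outer face in the crown conformation, assisted by hydrogen bonding to the 2α-hydroxyl, giving the 1β,10α-epoxide (1R,10R).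

**Compound list**

1 | acrolein (prop-2-enal) | C=CC=O | starting material
2 | 3-[(4-methoxybenzyl)oxy]propanal | O=CCCOCc1ccc(OC)cc1 | intermediate
3 | ethyl vinyl ketone (pent-1-en-3-one) | CCC(=O)C=C | starting material
4 | (S)-2-{[(4-methoxybenzyl)oxy]methyl}-5-oxoheptanal | O=C[C@H](COCc1ccc(OC)cc1)CCC(=O)CC | intermediate
5 | (R)-4-{[(4-methoxybenzyl)oxy]methyl}-2-methylcyclohex-2-en-1-one | CC1=C[C@H](COCc2ccc(OC)cc2)CCC1=O | intermediate
6 | 1,3-dithiane | C1CSCSC1 | starting material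
7 | allyl bromide (3-bromoprop-1-ene) | C=CCBr | starting material
8 | 2-lithio-1,3-dithiane | [Li]C1SCCCS1 | intermediate
9 | lithium enolate of the conjugate adduct (C1–O–Li, C1=C10; dithianyl at C5 trans to CH2OPMB at C4) | [Li]OC1=C(C)[C@@H](C2SCCCS2)[C@H](COCc2ccc(OC)cc2)CC1 | intermediate
10 | (2R,3S,4R)-2-allyl-3-(1,3-dithian-2-yl)-4-{[(4-methoxybenzyl)oxy]methyl}-2-methylcyclohexan-1-one (allyl trans to dithianyl, dithianyl trans to CH2OPMB) | O=C1CC[C@@H](COCc2ccc(OC)cc2)[C@H](C2SCCCS2)[C@@]1(C)CC=C | intermediate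
11 | (1S,2R,6R)-2-allyl-6-{[(4-methoxybenzyl)oxy]methyl}-2-methyl-3-oxocyclohexane-1-carbaldehyde | O=C1CC[C@@H](COCc2ccc(OC)cc2)[C@H](C=O)[C@@]1(C)CC=C | intermediate
12 | 3-bromobut-3-en-1-ol | OCCC(Br)=C | starting material
13 | (2R,3S,4R)-2-allyl-3-[(1R)-1,4-dihydroxy-2-methylidenebutyl]-4-{[(4-methoxybenzyl)oxy]methyl}-2-methylcyclohexan-1-one | O=C1CC[C@@H](COCc2ccc(OC)cc2)[C@H]([C@@H](O)C(=C)CCO)[C@@]1(C)CC=C | intermediate
14 | lactol: as 15 but with C12 as a hemiacetal CH(OH) (anomers) | O=C1CC[C@@H](COCc2ccc(OC)cc2)[C@H]([C@H]2OC(O)CC2=C)[C@@]1(C)CC=C | intermediate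
15 | (2R,3S,4R)-2-allyl-4-{[(4-methoxybenzyl)oxy]methyl}-2-methyl-3-[(2R)-3-methylidene-5-oxooxolan-2-yl]cyclohexan-1-one | O=C1CC[C@@H](COCc2ccc(OC)cc2)[C@H]([C@H]2OC(=O)CC2=C)[C@@]1(C)CC=C | intermediate
16 | 15-[(4-methoxybenzyl)oxy]-1-oxo-13-nor-eudesm-7-en-12,6α-olide (trans-decalin, 10β-CH3, 5α-H, 4α-CH2OPMB, 6β-H) | O=C1CC[C@@H](COCc2ccc(OC)cc2)[C@@H]2[C@H]3OC(=O)CC3=CC[C@@]12C | intermediate
17 | C1=C2 tert-butyldimethylsilyl enol ether of 16 | CC(C)(C)[Si](C)(C)OC1=CC[C@@H](COCc2ccc(OC)cc2)[C@@H]2[C@H]3OC(=O)CC3=CC[C@@]12C | intermediate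
18 | 2α-(tert-butyldimethylsilyloxy)-15-[(4-methoxybenzyl)oxy]-1-oxo-13-nor-eudesm-7-en-12,6α-olide | O=C1[C@@H](O[Si](C)(C)C(C)(C)C)C[C@@H](COCc2ccc(OC)cc2)[C@@H]2[C@H]3OC(=O)CC3=CC[C@@]12C | intermediate
19 | organoborane: 1β-O-boryl, 8α-C-boryl adduct of 18 (7α-H) | BO[C@@H]1[C@@H](O[Si](C)(C)C(C)(C)C)C[C@@H](COCc2ccc(OC)cc2)[C@@H]2[C@H]3OC(=O)C[C@@H]3[C@@H](B)C[C@@]12C | intermediate
20 | 2α-(tert-butyldimethylsilyloxy)-1β,8α-dihydroxy-15-[(4-methoxybenzyl)oxy]-13-nor-eudesman-12,6α-olide (7α-H, trans-lactone) | O[C@@H]1[C@@H](O[Si](C)(C)C(C)(C)C)C[C@@H](COCc2ccc(OC)cc2)[C@@H]2[C@H]3OC(=O)C[C@@H]3[C@@H](O)C[C@@]12C | intermediate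
21 | trilithium salt of 20 (1-O-Li, 8-O-Li, lactone enolate C12(OLi)=C11) | [Li]O[C@@H]1[C@@H](O[Si](C)(C)C(C)(C)C)C[C@@H](COCc2ccc(OC)cc2)[C@@H]2[C@H]3OC(O[Li])=C[C@@H]3[C@@H](O[Li])C[C@@]12C | intermediate
22 | 13-(dimethylamino)-2α-(tert-butyldimethylsilyloxy)-1β,8α-dihydroxy-15-[(4-methoxybenzyl)oxy]eudesman-12,6α-olide (C11 epimer mixture, C11 left undefined) | O[C@@H]1[C@@H](O[Si](C)(C)C(C)(C)C)C[C@@H](COCc2ccc(OC)cc2)[C@@H]2[C@H]3OC(=O)C(CN(C)C)[C@@H]3[C@@H](O)C[C@@]12C | intermediate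
23 | angelic acid ((Z)-2-methylbut-2-enoic acid) | C/C=C(/C)C(=O)O | starting material
24 | angelic 2,4,6-trichlorobenzoic anhydride | C/C=C(/C)C(=O)OC(=O)c1c(Cl)cc(Cl)cc1Cl | intermediate
25 | 8α-angelate of 22 (1β-OH free) | O[C@@H]1[C@@H](O[Si](C)(C)C(C)(C)C)C[C@@H](COCc2ccc(OC)cc2)[C@@H]2[C@H]3OC(=O)C(CN(C)C)[C@@H]3[C@@H](OC(=O)/C(C)=C\C)C[C@@]12C | intermediate
26 | 1β-mesylate of 25 | CS(=O)(=O)O[C@@H]1[C@@H](O[Si](C)(C)C(C)(C)C)C[C@@H](COCc2ccc(OC)cc2)[C@@H]2[C@H]3OC(=O)C(CN(C)C)[C@@H]3[C@@H](OC(=O)/C(C)=C\C)C[C@@]12C | intermediate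
27 | 15-alcohol: 26 without the PMB group | CS(=O)(=O)O[C@@H]1[C@@H](O[Si](C)(C)C(C)(C)C)C[C@@H](CO)[C@@H]2[C@H]3OC(=O)C(CN(C)C)[C@@H]3[C@@H](OC(=O)/C(C)=C\C)C[C@@]12C | intermediate
28 | 15-aldehyde: 8α-angeloyloxy-13-(dimethylamino)-2α-(tert-butyldimethylsilyloxy)-1β-(methanesulfonyloxy)-15-oxoeudesman-12,6α-olide | CS(=O)(=O)O[C@@H]1[C@@H](O[Si](C)(C)C(C)(C)C)C[C@@H](C=O)[C@@H]2[C@H]3OC(=O)C(CN(C)C)[C@@H]3[C@@H](OC(=O)/C(C)=C\C)C[C@@]12C | intermediate
29 | pyrrolidine enamine of 28 (C15=C4) | CS(=O)(=O)O[C@@H]1[C@@H](O[Si](C)(C)C(C)(C)C)CC(=CN2CCCC2)[C@@H]3[C@H]4OC(=O)C(CN(C)C)[C@@H]4[C@@H](OC(=O)/C(C)=C\C)C[C@@]13C | intermediate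
30 | (1(10)E,4Z)-8α-angeloyloxy-13-(dimethylamino)-2α-(tert-butyldimethylsilyloxy)-15-oxogermacra-1(10),4-dien-12,6α-olide (C15 cis to C6) | CN(C)CC1C(=O)O[C@@H]2/C=C(\C=O)C[C@H](O[Si](C)(C)C(C)(C)C)/C=C(\C)C[C@H](OC(=O)/C(C)=C\C)[C@@H]12 | intermediate
31 | (1(10)E,4Z)-8α-angeloyloxy-13-(dimethylamino)-2α-(tert-butyldimethylsilyloxy)-15-hydroxygermacra-1(10),4-dien-12,6α-olide | CN(C)CC1C(=O)O[C@@H]2/C=C(\CO)C[C@H](O[Si](C)(C)C(C)(C)C)/C=C(\C)C[C@H](OC(=O)/C(C)=C\C)[C@@H]12 | intermediate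
32 | N-methyl ammonium iodide (methiodide) of 31 | C[N+](C)(C)CC1C(=O)O[C@@H]2/C=C(\CO)C[C@H](O[Si](C)(C)C(C)(C)C)/C=C(\C)C[C@H](OC(=O)/C(C)=C\C)[C@@H]12.[I-] | intermediate
33 | 2-O-tert-butyldimethylsilyl ether of 34 | C=C1C(=O)O[C@@H]2/C=C(\CO)C[C@H](O[Si](C)(C)C(C)(C)C)/C=C(\C)C[C@H](OC(=O)/C(C)=C\C)[C@@H]12 | intermediate
34 | 8α-angeloyloxy-2α,15-dihydroxygermacra-1(10)E,4Z,11(13)-trien-12,6α-olide | C=C1C(=O)O[C@@H]2/C=C(\CO)C[C@H](O)/C=C(\C)C[C@H](OC(=O)/C(C)=C\C)[C@@H]12 | intermediate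
35 | 8α-angeloyloxy-1β,10α-epoxy-2α,15-dihydroxygermacra-4Z,11(13)-dien-12,6α-olide | C=C1C(=O)O[C@@H]2/C=C(\CO)C[C@H](O)[C@H]3O[C@]3(C)C[C@H](OC(=O)/C(C)=C\C)[C@@H]12 | target

**Step count and risks**

Total steps: 17. Longest linear sequence: 17 (steps 1–17 from acrolein).

The three steps most likely to fail:

Step 15 (the new amine-catalysed fragmentation): the neutral enamine may be too weak a donor to ionise the secondary mesylate. The fallback sets out from aldehyde 28 and comes back at alcohol 31. It uses the known stoichiometric enolate-assisted 1,4-fragmentation: KN(SiMe3)2 (1.05 equiv), THF, −78 → 20 °C deprotonates the aldehyde selectively to the potassium enolate F3, which fragments to dienal 30; this is reduced in the same flask (CeCl3·7H2O, NaBH4, MeOH, −30 °C) to 31.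

Step 3 (tandem dithiane 1,4-addition/allylation): 1,2-addition or poor enolate trapping on the α-methyl enone is possible. The fallback sets out from enone 5 and comes back at aldehyde 11. A hydroxymethyl anion equivalent replaces the formyl anion equivalent: CuI-catalysed conjugate addition of (i-PrO)Me2SiCH2MgCl (THF, −78 °C) with trapping of the enolate by allyl bromide 7 (HMPA) gives the silylmethyl ketone F1. Tamao–Fleming oxidation (KF, KHCO3, H2O2, THF/MeOH) gives the hydroxymethyl ketone F2, and Dess–Martin oxidation of F2 gives 11.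

Step 17 (chemoselective epoxidation): the C15 allylic alcohol could steer some peracid to C4=C5. The fallback sets out from diol 34 and comes back at target 35. The primary C15 alcohol is silylated selectively (t-BuMe2SiCl, imidazole, CH2Cl2, 0 °C) to the silyl ether F4. Hydroxyl-directed epoxidation from the 2α-hydroxyl alone (VO(acac)2 cat., t-BuOOH, CH2Cl2, 0 °C) gives the epoxide F5, and HF·pyridine/pyridine in THF removes the silyl group to give 35.

Further compounds
F1 | step 3 | (2R,3S,4R)-2-allyl-3-{[dimethyl(propan-2-yloxy)silyl]methyl}-4-{[(4-methoxybenzyl)oxy]methyl}-2-methylcyclohexan-1-one | O=C1CC[C@@H](COCc2ccc(OC)cc2)[C@H](C[Si](C)(C)OC(C)C)[C@@]1(C)CC=C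
F2 | step 3 | (2R,3S,4R)-2-allyl-3-(hydroxymethyl)-4-{[(4-methoxybenzyl)oxy]methyl}-2-methylcyclohexan-1-one | O=C1CC[C@@H](COCc2ccc(OC)cc2)[C@H](CO)[C@@]1(C)CC=C
F3 | step 15 | potassium enolate of aldehyde 28 (C15(OK)=C4) | CS(=O)(=O)O[C@@H]1[C@@H](O[Si](C)(C)C(C)(C)C)CC(=CO[K])[C@@H]2[C@H]3OC(=O)C(CN(C)C)[C@@H]3[C@@H](OC(=O)/C(C)=C\C)C[C@@]12C
F4 | step 17 | 15-O-tert-butyldimethylsilyl ether of 34 | C=C1C(=O)O[C@@H]2/C=C(\CO[Si](C)(C)C(C)(C)C)C[C@H](O)/C=C(\C)C[C@H](OC(=O)/C(C)=C\C)[C@@H]12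
F5 | step 17 | 15-O-tert-butyldimethylsilyl ether of 35 | C=C1C(=O)O[C@@H]2/C=C(\CO[Si](C)(C)C(C)(C)C)C[C@H](O)[C@H]3O[C@]3(C)C[C@H](OC(=O)/C(C)=C\C)[C@@H]12
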